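**Retrosynthetic overview**

1. Target 30 has ring A (2,3-dimethyl-dihydropyran-4-one: O1, C2, C3, C4, C4a, C8a), ring B (carbocycle C4a–C5–C6–C7–C8–C8a with quaternary C6) and ring C (cyclobutane); the last step is hydrolysis of methyl ester 29.
2. Ring B is cut at C5–C6 and C7–C8. C6–C7 plus the prenyl CH2–CH go back to γ-butyrolactone 25 (C7 = lactone carbonyl, C6 = α-carbon, prenyl CH = O-bearing carbon carrying CMe2P(O)Ph2). C5, C4a, C8a and C8 come from ring A acid 12 (C5 = carboxyl carbon, C8 = its 6-CH2).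
3. Enabling feature: C6 is the quaternary α-carbon between the C7 ketone and the C5 enol carbon, C8 is the vinylogous γ-carbon of the C5 and C4 carbonyls through C8a=C4a, and the prenyl alkene carbon lies γ to C7. A temporary lactone can therefore fix the enolate geometry and face at C6, and its ring oxygen can leave C7 and then depart with phosphorus as the prenyl double bond.
4. Fragments: 12 from methyl (3R)-3-hydroxybutanoate (Fráter–Seebach methylation sets C2/C3) and desymmetrised 3-phenylglutaric anhydride (benzylic centre); ring C from (1S,5S)-(−)-verbenone; lactone 23 from isopropyldiphenylphosphine oxide and succinic anhydride by CBS reduction.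
5. Order of ring formation: ring C (chiral pool), ring A (step 6), temporary lactone (step 13), ring B (step 15, with loss of the lactone).

Key step: step 15

Assumption: in step 1 the cinchona catalyst is used in whichever pseudo-enantiomeric form ((DHQD)2AQN or (DHQ)2AQN) delivers the (S)-hemiester; the sense of induction for this substrate is not asserted here.

**Route**

Step 1
Reactants: 1 3-phenylglutaric anhydride
Product: 2 (3S)-5-methoxy-5-oxo-3-phenylpentanoic acid
Conditions: MeOH (10 equiv), (DHQD)2AQN (0.1 equiv), Et2O, −30 °C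
Reagents that add atoms: methanol, CO
Why: Cinchona-alkaloid-catalysed enantioselective alcoholysis (desymmetrisation) of the prochiral anhydride, in which the catalyst acts as general base and directs methanol to one enantiotopic carbonyl, should set the benzylic centre as (S).

Step 2
Reactants: 3 methyl (3R)-3-hydroxybutanoate
Product: 4 methyl (2R,3R)-3-hydroxy-2-methylbutanoate
Conditions: LiN(iPr)2 (LDA, 2.2 equiv), THF, −50 → −20 °C; MeI, DMPU, −78 → 0 °C
Reagents that add atoms: iodomethane, CI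
Why: Fráter–Seebach alkylation, in which the chelated dianion is methylated anti to the carbinol substituent, should give the anti (2R,3R) product.

Step 3
Reactants: 4 methyl (2R,3R)-3-hydroxy-2-methylbutanoate
Product: 5 methyl (2R,3R)-3-[(tert-butyldimethylsilyl)oxy]-2-methylbutanoate
Conditions: TBSCl, imidazole, DMF, rt
Reagents that add atoms: tert-butyldimethylsilyl chloride, CC(C)(C)[Si](C)(C)Cl
Why: Standard silylation protects the secondary alcohol against O-acylation in step 5.

Step 4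
Reactants: 5 methyl (2R,3R)-3-[(tert-butyldimethylsilyl)oxy]-2-methylbutanoate; 6 tert-butyl acetate
Product: 7 tert-butyl (4R,5R)-5-[(tert-butyldimethylsilyl)oxy]-4-methyl-3-oxohexanoate
Conditions: 6, LiN(iPr)2 (3.2 equiv each), THF, −78 °C; then 5, −78 → −30 °C
Reagents that add atoms: none
Why: Crossed Claisen condensation with the lithium enolate of 6; the excess enolate converts the β-keto ester into its enolate, which should protect the C4 stereocentre from epimerisation.

Step 5
Reactants: 7 tert-butyl (4R,5R)-5-[(tert-butyldimethylsilyl)oxy]-4-methyl-3-oxohexanoate; 2 (3S)-5-methoxy-5-oxo-3-phenylpentanoic acid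
Product: 9 tert-butyl (4R,5R)-5-[(tert-butyldimethylsilyl)oxy]-2-[(3S)-5-methoxy-5-oxo-3-phenylpentanoyl]-4-methyl-3-oxohexanoate (C2 enolised), via acid chloride 8 (not isolated)
Conditions: 2, (COCl)2, DMF (cat.), CH2Cl2, 0 °C → rt, evaporate; then 7, MgCl2, pyridine, CH2Cl2, 0 °C → rt
Reagents that add atoms: none
Why: Magnesium-mediated soft enolisation of the β-keto ester and C-acylation by the acid chloride (Claisen-type acylation), the magnesium chelate favouring carbon over oxygen.

Step 6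
Reactants: 9 tert-butyl (4R,5R)-5-[(tert-butyldimethylsilyl)oxy]-2-[(3S)-5-methoxy-5-oxo-3-phenylpentanoyl]-4-methyl-3-oxohexanoate
Product: 11 tert-butyl (2R,3R)-6-[(2S)-4-methoxy-4-oxo-2-phenylbutyl]-2,3-dimethyl-4-oxo-3,4-dihydro-2H-pyran-5-carboxylate, via hydroxy tricarbonyl 10 (not isolated)
Conditions: HF·pyridine, THF, 0 °C → rt; then PPTS (0.2 equiv), 4 Å molecular sieves, toluene, 50 °C
Reagents that add atoms: none
Why: Desilylation followed by acid-catalysed cyclodehydration (hemiketal formation of the δ-hydroxyl on the side-chain ketone, then loss of water) should close ring A as the vinylogous ester; the hindered tert-butyl ester should not lactonise, and the trans-dimethyl arrangement is the thermodynamic one.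

Step 7
Reactants: 11 tert-butyl (2R,3R)-6-[(2S)-4-methoxy-4-oxo-2-phenylbutyl]-2,3-dimethyl-4-oxo-3,4-dihydro-2H-pyran-5-carboxylate
Product: 12 (2R,3R)-6-[(2S)-4-methoxy-4-oxo-2-phenylbutyl]-2,3-dimethyl-4-oxo-3,4-dihydro-2H-pyran-5-carboxylic acid
Conditions: CF3CO2H/CH2Cl2 (1:4), 0 °C → rt
Reagents that add atoms: none
Why: Acidolysis of the tert-butyl ester with loss of isobutene; the methyl ester and the vinylogous ester should survive, and the acid is stabilised by hydrogen bonding to the C4 carbonyl.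

Step 8
Reactants: 13 (1S,5S)-(−)-verbenone
Product: 14 (1S,3R)-3-acetyl-2,2-dimethylcyclobutane-1-carboxylic acid (cis-pinononic acid)
Conditions: RuCl3·xH2O (2 mol%), NaIO4 (4.1 equiv), EtOAc/MeCN/H2O, rt
Reagents that add atoms: sodium periodate, [Na+].[O-]I(=O)(=O)=O; water, O
Why: Oxidative cleavage of the enone C=C by catalytic RuO4 (generated from RuCl3 and NaIO4) with loss of the former C3 as CO2; neither ring stereocentre is touched, so the cis cyclobutane is carried over from the terpene.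

Step 9
Reactants: 14 (1S,3R)-3-acetyl-2,2-dimethylcyclobutane-1-carboxylic acid
Product: 15 (1S,3S)-2,2-dimethyl-3-(prop-1-en-2-yl)cyclobutane-1-carboxylic acid
Conditions: Ph3PCH3Br (2.5 equiv), KOtBu (2.5 equiv), THF, 0 °C; then 14, 0 °C → rt
Reagents that add atoms: methyltriphenylphosphonium bromide, C[P+](c1ccccc1)(c1ccccc1)c1ccccc1.[Br-]
Why: Wittig methylenation of the methyl ketone on the carboxylate salt; the ylide is consumed faster than the ketone enolises, so the cis relationship should be kept.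

Step 10
Reactants: 15 (1S,3S)-2,2-dimethyl-3-(prop-1-en-2-yl)cyclobutane-1-carboxylic acid
Product: 16 [(1S,3S)-2,2-dimethyl-3-(prop-1-en-2-yl)cyclobutyl]methanol
Conditions: LiAlH4, Et2O, 0 °C → rt
Reagents that add atoms: none
Why: Hydride reduction of the acid to the primary alcohol; the isolated alkene is inert.

Step 11
Reactants: 17 isopropyldiphenylphosphine
Product: 18 isopropyldiphenylphosphine oxide
Conditions: H2O2 (30% aq.), acetone, 0 °C
Reagents that add atoms: hydrogen peroxide, OO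
Why: Clean oxidation of the tertiary phosphine at phosphorus.

Step 12
Reactants: 18 isopropyldiphenylphosphine oxide; 19 succinic anhydride
Product: 21 methyl 5-(diphenylphosphoryl)-5-methyl-4-oxohexanoate, via keto acid 20 (not isolated)
Conditions: 18, n-BuLi, THF, −78 °C; 19, −78 → 0 °C; then DMF, MeI, rt
Reagents that add atoms: iodomethane, CI
Why: The α-lithiated phosphine oxide is acylated by ring-opening of the anhydride (the carboxylate formed prevents a second addition), and the lithium carboxylate is then O-methylated.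

Step 13
Reactants: 21 methyl 5-(diphenylphosphoryl)-5-methyl-4-oxohexanoate
Product: 23 (5S)-5-[2-(diphenylphosphoryl)propan-2-yl]oxolan-2-one, via hydroxy ester 22 (not isolated)
Conditions: (R)-2-methyl-CBS-oxazaborolidine (0.2 equiv), BH3·SMe2, THF, −20 °C; MeOH; then TsOH·H2O (cat.), toluene, 60 °C
Reagents that add atoms: none
Why: Corey–Bakshi–Shibata reduction with the quaternary CMe2P(O)Ph2 group as the large substituent should give the (S)-carbinol, which lactonises under acid; β-hydroxy phosphine oxides are stable to these conditions.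

Step 14
Reactants: 23 (5S)-5-[2-(diphenylphosphoryl)propan-2-yl]oxolan-2-one; 16 [(1S,3S)-2,2-dimethyl-3-(prop-1-en-2-yl)cyclobutyl]methanol
Product: 25 (5S)-3-{[(1R,3S)-2,2-dimethyl-3-(prop-1-en-2-yl)cyclobutyl]methyl}-5-[2-(diphenylphosphoryl)propan-2-yl]oxolan-2-one (both C3 epimers), via triflate 24 (not isolated)
Conditions: 16, Tf2O, 2,6-lutidine, CH2Cl2, −78 °C, cold wash, used at once; 23, LiN(iPr)2, THF, −78 °C; then 24, −78 → −30 °C
Reagents that add atoms: none
Why: SN2 alkylation of the lactone lithium enolate by the primary triflate (enolate alkylation); the configuration at C3 does not matter because this centre becomes an enolate again in step 15.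

Step 15
Reactants: 25 (5S)-3-{[(1R,3S)-2,2-dimethyl-3-(prop-1-en-2-yl)cyclobutyl]methyl}-5-[2-(diphenylphosphoryl)propan-2-yl]oxolan-2-one; 12 (2R,3R)-6-[(2S)-4-methoxy-4-oxo-2-phenylbutyl]-2,3-dimethyl-4-oxo-3,4-dihydro-2H-pyran-5-carboxylic acid
Product: 29 methyl (3S)-3-[(2R,3R,6R)-6-{[(1R,3S)-2,2-dimethyl-3-(prop-1-en-2-yl)cyclobutyl]methyl}-5-hydroxy-2,3-dimethyl-6-(3-methylbut-2-en-1-yl)-4,7-dioxo-3,4,6,7-tetrahydro-2H-chromen-8-yl]-3-phenylpropanoate, via acid chloride 26 (not isolated), via acyl lactone 27 (not isolated), via hydroxy phosphine oxide 28 (not isolated)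
Conditions: 12, 1-chloro-N,N,2-trimethylprop-1-en-1-amine (1.05 equiv), CH2Cl2, 0 °C → rt, solvent exchanged for THF; 25, LiN(iPr)2 (1.05 equiv), THF, −78 °C, enolate added to 26 at −78 °C; then KN(SiMe3)2 (2.5 equiv), −78 °C → rt; aq. NH4Cl
Reagents that add atoms: none
Why: Proposed new method: the lithium enolate of 25 has its geometry fixed by the lactone ring and should be C-acylated by 26 (directly or through the vinylketene that 26 can give by loss of HCl) on the face anti to the bulky C5 substituent of the lactone, which forms the C5–C6 bond of ring B and sets C6 as (R), as in the known anti-selective quaternisation of γ-substituted butyrolactone enolates. KN(SiMe3)2 then deprotonates the 6-CH2 of the pyranone (the vinylogous γ-position of the C5 and C4 carbonyls, the future C8), and this extended enolate attacks the lactone carbonyl through carbon in a Dieckmann-type 6-(enolendo)-exo-trig acyl substitution that forms C7–C8, closes ring B and opens the temporary lactone. The potassium alkoxide set free is β to the diphenylphosphoryl group and should collapse by syn Horner–Wittig elimination of potassium diphenylphosphinate to the prenyl alkene, which removes the stereocentre that did the steering, makes the ring opening irreversible and leaves ring B as its stable enolate. The closest known reaction types are the Claisen C-acylation of ester enolates by acid chlorides, the base-mediated Claisen cyclisation of polyketide-type tricarbonyl esters to acylphloroglucinols and the Horner–Wittig olefination, which are merged here into one formal [4+2] annulation. The step needs C- and not O-acylation twice: in the first stage the lithium counter-ion and the acid chloride favour carbon, and in the second stage closure through C4a would give a four-membered ring while closure through the C4 carbonyl oxygen is the remaining competitor, which cold addition of the potassium base and slow warming should hold back. The stereocentres of ring A, ring C and the benzylic carbon lie away from the sites that are deprotonated, and the C3 methyl group is already trans to the C2 methyl group, the thermodynamic arrangement.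

Step 16
Reactants: 29 methyl (3S)-3-[(2R,3R,6R)-6-{[(1R,3S)-2,2-dimethyl-3-(prop-1-en-2-yl)cyclobutyl]methyl}-5-hydroxy-2,3-dimethyl-6-(3-methylbut-2-en-1-yl)-4,7-dioxo-3,4,6,7-tetrahydro-2H-chromen-8-yl]-3-phenylpropanoate
Product: 30 (3S)-3-[(2R,3R,6R)-6-{[(1R,3S)-2,2-dimethyl-3-(prop-1-en-2-yl)cyclobutyl]methyl}-5-hydroxy-2,3-dimethyl-6-(3-methylbut-2-en-1-yl)-4,7-dioxo-3,4,6,7-tetrahydro-2H-chromen-8-yl]-3-phenylpropanoic acid (CNP0103716.3)
Conditions: LiOH·H2O (3 equiv), THF/H2O (3:1), 0 °C → rt; then 0.5 M HCl to pH 3, 0 °C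
Reagents that add atoms: lithium hydroxide, [Li+].[OH-]
Why: Saponification of the methyl ester; ring B is present as its enolate under these conditions and is thereby shielded from hydroxide, and the cold, brief acidification should spare the prenyl and isopropenyl groups.

**Compound list**

1 | 3-phenylglutaric anhydride | O=C1CC(c2ccccc2)CC(=O)O1 | starting material
2 | (3S)-5-methoxy-5-oxo-3-phenylpentanoic acid | COC(=O)C[C@H](CC(=O)O)c1ccccc1 | intermediate
3 | methyl (3R)-3-hydroxybutanoate | COC(=O)C[C@@H](C)O | starting material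
4 | methyl (2R,3R)-3-hydroxy-2-methylbutanoate | COC(=O)[C@H](C)[C@@H](C)O | intermediate
5 | methyl (2R,3R)-3-[(tert-butyldimethylsilyl)oxy]-2-methylbutanoate | COC(=O)[C@H](C)[C@@H](C)O[Si](C)(C)C(C)(C)C | intermediate
6 | tert-butyl acetate | CC(=O)OC(C)(C)C | starting material
7 | tert-butyl (4R,5R)-5-[(tert-butyldimethylsilyl)oxy]-4-methyl-3-oxohexanoate | CC(C)(C)OC(=O)CC(=O)[C@H](C)[C@@H](C)O[Si](C)(C)C(C)(C)C | intermediate
8 | methyl (3R)-5-chloro-5-oxo-3-phenylpentanoate (acid chloride of 2) | COC(=O)C[C@H](CC(=O)Cl)c1ccccc1 | intermediate (not isolated)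
9 | tert-butyl (4R,5R)-5-[(tert-butyldimethylsilyl)oxy]-2-[(3S)-5-methoxy-5-oxo-3-phenylpentanoyl]-4-methyl-3-oxohexanoate (C2 enolised) | COC(=O)C[C@H](CC(=O)C(C(=O)OC(C)(C)C)C(=O)[C@H](C)[C@@H](C)O[Si](C)(C)C(C)(C)C)c1ccccc1 | intermediate
10 | tert-butyl (4R,5R)-5-hydroxy-2-[(3S)-5-methoxy-5-oxo-3-phenylpentanoyl]-4-methyl-3-oxohexanoate | COC(=O)C[C@H](CC(=O)C(C(=O)OC(C)(C)C)C(=O)[C@H](C)[C@@H](C)O)c1ccccc1 | intermediate (not isolated)
11 | tert-butyl (2R,3R)-6-[(2S)-4-methoxy-4-oxo-2-phenylbutyl]-2,3-dimethyl-4-oxo-3,4-dihydro-2H-pyran-5-carboxylate | COC(=O)C[C@H](CC1=C(C(=O)OC(C)(C)C)C(=O)[C@H](C)[C@@H](C)O1)c1ccccc1 | intermediate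
12 | (2R,3R)-6-[(2S)-4-methoxy-4-oxo-2-phenylbutyl]-2,3-dimethyl-4-oxo-3,4-dihydro-2H-pyran-5-carboxylic acid | COC(=O)C[C@H](CC1=C(C(=O)O)C(=O)[C@H](C)[C@@H](C)O1)c1ccccc1 | intermediate
13 | (1S,5S)-(−)-verbenone | O=C1C=C(C)[C@@H]2C[C@H]1C2(C)C | starting material
14 | (1S,3R)-3-acetyl-2,2-dimethylcyclobutane-1-carboxylic acid | CC(=O)[C@@H]1C[C@H](C(=O)O)C1(C)C | intermediate
15 | (1S,3S)-2,2-dimethyl-3-(prop-1-en-2-yl)cyclobutane-1-carboxylic acid | C=C(C)[C@@H]1C[C@H](C(=O)O)C1(C)C | intermediate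
16 | [(1S,3S)-2,2-dimethyl-3-(prop-1-en-2-yl)cyclobutyl]methanol | C=C(C)[C@@H]1C[C@H](CO)C1(C)C | intermediate
17 | isopropyldiphenylphosphine | CC(C)P(c1ccccc1)c1ccccc1 | starting material
18 | isopropyldiphenylphosphine oxide | CC(C)P(=O)(c1ccccc1)c1ccccc1 | intermediate
19 | succinic anhydride | O=C1CCC(=O)O1 | starting material
20 | 5-(diphenylphosphoryl)-5-methyl-4-oxohexanoic acid | OC(=O)CCC(=O)C(C)(C)P(=O)(c1ccccc1)c1ccccc1 | intermediate (not isolated)
21 | methyl 5-(diphenylphosphoryl)-5-methyl-4-oxohexanoate | COC(=O)CCC(=O)C(C)(C)P(=O)(c1ccccc1)c1ccccc1 | intermediate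
22 | methyl (4S)-5-(diphenylphosphoryl)-4-hydroxy-5-methylhexanoate | COC(=O)CC[C@H](O)C(C)(C)P(=O)(c1ccccc1)c1ccccc1 | intermediate (not isolated)
23 | (5S)-5-[2-(diphenylphosphoryl)propan-2-yl]oxolan-2-one | O=C1O[C@H](C(C)(C)P(=O)(c2ccccc2)c2ccccc2)CC1 | intermediate
24 | [(1S,3S)-2,2-dimethyl-3-(prop-1-en-2-yl)cyclobutyl]methyl trifluoromethanesulfonate | C=C(C)[C@@H]1C[C@H](COS(=O)(=O)C(F)(F)F)C1(C)C | intermediate (not isolated)
25 | (5S)-3-{[(1R,3S)-2,2-dimethyl-3-(prop-1-en-2-yl)cyclobutyl]methyl}-5-[2-(diphenylphosphoryl)propan-2-yl]oxolan-2-one (both C3 epimers) | O=C1O[C@H](C(C)(C)P(=O)(c2ccccc2)c2ccccc2)CC1C[C@H]3C[C@@H](C(C)=C)C3(C)C | intermediate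
26 | (2R,3R)-6-[(2S)-4-methoxy-4-oxo-2-phenylbutyl]-2,3-dimethyl-4-oxo-3,4-dihydro-2H-pyran-5-carbonyl chloride | COC(=O)C[C@H](CC1=C(C(=O)Cl)C(=O)[C@H](C)[C@@H](C)O1)c1ccccc1 | intermediate (not isolated)
27 | methyl (3S)-4-{(2R,3R)-5-[(3S,5S)-3-{[(1R,3S)-2,2-dimethyl-3-(prop-1-en-2-yl)cyclobutyl]methyl}-5-[2-(diphenylphosphoryl)propan-2-yl]-2-oxooxolane-3-carbonyl]-2,3-dimethyl-4-oxo-3,4-dihydro-2H-pyran-6-yl}-3-phenylbutanoate | O=C1O[C@H](C(C)(C)P(=O)(c2ccccc2)c2ccccc2)C[C@@]1(C[C@H]3C[C@@H](C(C)=C)C3(C)C)C(=O)C4=C(C[C@@H](CC(=O)OC)c5ccccc5)O[C@H](C)[C@@H](C)C4=O | intermediate (not isolated)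
28 | methyl (3S)-3-[(2R,3R,6S)-6-{[(1R,3S)-2,2-dimethyl-3-(prop-1-en-2-yl)cyclobutyl]methyl}-6-[(2S)-3-(diphenylphosphoryl)-2-hydroxy-3-methylbutyl]-5-hydroxy-2,3-dimethyl-4,7-dioxo-3,4,6,7-tetrahydro-2H-chromen-8-yl]-3-phenylpropanoate | C=C(C)[C@@H]1C[C@H](C[C@@]2(C[C@H](O)C(C)(C)P(=O)(c3ccccc3)c3ccccc3)C(=O)C([C@@H](CC(=O)OC)c3ccccc3)=C3O[C@H](C)[C@@H](C)C(=O)C3=C2O)C1(C)C | intermediate (not isolated)
29 | methyl (3S)-3-[(2R,3R,6R)-6-{[(1R,3S)-2,2-dimethyl-3-(prop-1-en-2-yl)cyclobutyl]methyl}-5-hydroxy-2,3-dimethyl-6-(3-methylbut-2-en-1-yl)-4,7-dioxo-3,4,6,7-tetrahydro-2H-chromen-8-yl]-3-phenylpropanoate | C=C(C)[C@@H]1C[C@H](C[C@@]2(CC=C(C)C)C(=O)C([C@@H](CC(=O)OC)c3ccccc3)=C3O[C@H](C)[C@@H](C)C(=O)C3=C2O)C1(C)C | intermediate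
30 | (3S)-3-[(2R,3R,6R)-6-{[(1R,3S)-2,2-dimethyl-3-(prop-1-en-2-yl)cyclobutyl]methyl}-5-hydroxy-2,3-dimethyl-6-(3-methylbut-2-en-1-yl)-4,7-dioxo-3,4,6,7-tetrahydro-2H-chromen-8-yl]-3-phenylpropanoic acid | C=C(C)[C@@H]1C[C@H](C[C@@]2(CC=C(C)C)C(=O)C([C@@H](CC(=O)O)c3ccccc3)=C3O[C@H](C)[C@@H](C)C(=O)C3=C2O)C1(C)C | target

**Summary**

Total step count: 16. Longest linear sequence: 8 steps (steps 2, 3, 4, 5, 6, 7, 15, 16, from methyl (3R)-3-hydroxybutanoate).

**Steps most likely to fail**

Step 15 (proposed new method). What may go wrong: O-acylation of the hindered lactone enolate, proton transfer from the acidic 6-CH2 of 26 that quenches the enolate, ring closure through the C4 carbonyl oxygen to an enol lactone, or a Dieckmann addition that does not go forward. The fallback makes ring B aromatic first and quaternises C6 afterwards with known chemistry, at the price of stereocontrol at C6. It sets out from 24 and 26 and rejoins the route at 29.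
- Triflate 24 alkylates sodium dimethyl malonate (NaH, THF/DMF) to dimethyl 2-{[(1R,3S)-2,2-dimethyl-3-(prop-1-en-2-yl)cyclobutyl]methyl}propanedioate F1.
- Dealkoxycarbonylation (LiCl, wet DMSO, heat) gives methyl 3-[(1S,3S)-2,2-dimethyl-3-(prop-1-en-2-yl)cyclobutyl]propanoate F2.
- The lithium enolate of F2 (LiN(iPr)2, THF, −78 °C) is C-acylated by 26 to the β-keto ester methyl 2-{[(1R,3S)-2,2-dimethyl-3-(prop-1-en-2-yl)cyclobutyl]methyl}-3-{(2R,3R)-6-[(2S)-4-methoxy-4-oxo-2-phenylbutyl]-2,3-dimethyl-4-oxo-3,4-dihydro-2H-pyran-5-yl}-3-oxopropanoate F3.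
- Excess LiN(SiMe3)2 closes ring B by Dieckmann condensation of the C8 carbanion on the methyl ester, and the product tautomerises to the aromatic chromanone methyl (3S)-3-[(2R,3R)-6-{[(1R,3S)-2,2-dimethyl-3-(prop-1-en-2-yl)cyclobutyl]methyl}-5,7-dihydroxy-2,3-dimethyl-4-oxo-3,4-dihydro-2H-chromen-8-yl]-3-phenylpropanoate F4.
- Dearomative C-prenylation at C6 (prenyl bromide, NaOMe, MeOH, 0 °C), the classical route to gem-dialkylated acylphloroglucinols, should go to the less hindered carbon between the two hydroxyls. It gives 29 together with its C6 epimer methyl (3S)-3-[(2R,3R,6S)-6-{[(1R,3S)-2,2-dimethyl-3-(prop-1-en-2-yl)cyclobutyl]methyl}-5-hydroxy-2,3-dimethyl-6-(3-methylbut-2-en-1-yl)-4,7-dioxo-3,4,6,7-tetrahydro-2H-chromen-8-yl]-3-phenylpropanoate F5, which is removed by chromatography.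

Step 14. What may go wrong: slow SN2 displacement at the β-branched carbon, or ionisation of the cyclobutylcarbinyl triflate with ring expansion. The fallback makes the C–C bond by olefination and conjugate reduction. It sets out from 16 and 23 and returns at 25.
- Oxidation of 16 (Dess–Martin periodinane, NaHCO3, CH2Cl2) gives (1S,3S)-2,2-dimethyl-3-(prop-1-en-2-yl)cyclobutane-1-carbaldehyde F6.
- Lactone 23 is converted (LiN(iPr)2, ClP(O)(OEt)2, then a second equivalent of LiN(iPr)2 for the enol phosphate to phosphonate shift) into diethyl {(5S)-5-[2-(diphenylphosphoryl)propan-2-yl]-2-oxooxolan-3-yl}phosphonate F7.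
- Horner–Wadsworth–Emmons reaction of F7 with F6 under LiCl/iPr2NEt in MeCN, mild enough for the epimerisable aldehyde, gives (5S)-3-{[(1R,3S)-2,2-dimethyl-3-(prop-1-en-2-yl)cyclobutyl]methylidene}-5-[2-(diphenylphosphoryl)propan-2-yl]oxolan-2-one F8.
- 1,4-Reduction with LiBH(s-Bu)3 (THF, −78 °C) gives 25.

Step 6. What may go wrong: closure of the hydroxyl on the ester carbonyl (lactone formation), loss of the tert-butyl ester followed by decarboxylation, or epimerisation at C3 before ring closure. The fallback closes ring A without the 2-acyl tricarbonyl compound. It sets out from 7 and 2 and returns at 11.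
- Desilylation of 7 (HF·pyridine, THF) gives tert-butyl (4R,5R)-5-hydroxy-4-methyl-3-oxohexanoate F9.
- Acid 2 is converted by way of 8 and dimethylamine into methyl (3S)-5-(dimethylamino)-5-oxo-3-phenylpentanoate F10.
- O-Methylation of F10 with Me3OBF4 and then NaOMe gives the amide acetal methyl (3S)-5-(dimethylamino)-5,5-dimethoxy-3-phenylpentanoate F11.
- Condensation of F9 with F11 in toluene (Knoevenagel-type enaminone formation at the active methylene, then oxa-conjugate addition of the hydroxyl and loss of dimethylamine) gives 11.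

**Further compounds**

F1 | step 15 | dimethyl 2-{[(1R,3S)-2,2-dimethyl-3-(prop-1-en-2-yl)cyclobutyl]methyl}propanedioate | COC(=O)C(C[C@H]1C[C@@H](C(C)=C)C1(C)C)C(=O)OC
F2 | step 15 | methyl 3-[(1S,3S)-2,2-dimethyl-3-(prop-1-en-2-yl)cyclobutyl]propanoate | COC(=O)CC[C@H]1C[C@@H](C(C)=C)C1(C)C
F3 | step 15 | methyl 2-{[(1R,3S)-2,2-dimethyl-3-(prop-1-en-2-yl)cyclobutyl]methyl}-3-{(2R,3R)-6-[(2S)-4-methoxy-4-oxo-2-phenylbutyl]-2,3-dimethyl-4-oxo-3,4-dihydro-2H-pyran-5-yl}-3-oxopropanoate | COC(=O)C(C[C@H]1C[C@@H](C(C)=C)C1(C)C)C(=O)C2=C(C[C@@H](CC(=O)OC)c3ccccc3)O[C@H](C)[C@@H](C)C2=O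
F4 | step 15 | methyl (3S)-3-[(2R,3R)-6-{[(1R,3S)-2,2-dimethyl-3-(prop-1-en-2-yl)cyclobutyl]methyl}-5,7-dihydroxy-2,3-dimethyl-4-oxo-3,4-dihydro-2H-chromen-8-yl]-3-phenylpropanoate | COC(=O)C[C@@H](c1ccccc1)c1c(O)c(C[C@H]2C[C@@H](C(C)=C)C2(C)C)c(O)c2c1O[C@H](C)[C@@H](C)C2=O
F5 | step 15 | methyl (3S)-3-[(2R,3R,6S)-6-{[(1R,3S)-2,2-dimethyl-3-(prop-1-en-2-yl)cyclobutyl]methyl}-5-hydroxy-2,3-dimethyl-6-(3-methylbut-2-en-1-yl)-4,7-dioxo-3,4,6,7-tetrahydro-2H-chromen-8-yl]-3-phenylpropanoate | C=C(C)[C@@H]1C[C@H](C[C@]2(CC=C(C)C)C(=O)C([C@@H](CC(=O)OC)c3ccccc3)=C3O[C@H](C)[C@@H](C)C(=O)C3=C2O)C1(C)C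
F6 | step 14 | (1S,3S)-2,2-dimethyl-3-(prop-1-en-2-yl)cyclobutane-1-carbaldehyde | C=C(C)[C@@H]1C[C@H](C=O)C1(C)C
F7 | step 14 | diethyl {(5S)-5-[2-(diphenylphosphoryl)propan-2-yl]-2-oxooxolan-3-yl}phosphonate | O=C1O[C@H](C(C)(C)P(=O)(c2ccccc2)c2ccccc2)CC1P(=O)(OCC)OCC
F8 | step 14 | (5S)-3-{[(1R,3S)-2,2-dimethyl-3-(prop-1-en-2-yl)cyclobutyl]methylidene}-5-[2-(diphenylphosphoryl)propan-2-yl]oxolan-2-one | O=C1O[C@H](C(C)(C)P(=O)(c2ccccc2)c2ccccc2)CC1=C[C@H]3C[C@@H](C(C)=C)C3(C)C
F9 | step 6 | tert-butyl (4R,5R)-5-hydroxy-4-methyl-3-oxohexanoate | CC(C)(C)OC(=O)CC(=O)[C@H](C)[C@@H](C)O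
F10 | step 6 | methyl (3S)-5-(dimethylamino)-5-oxo-3-phenylpentanoate | COC(=O)C[C@H](CC(=O)N(C)C)c1ccccc1
F11 | step 6 | methyl (3S)-5-(dimethylamino)-5,5-dimethoxy-3-phenylpentanoate | COC(=O)C[C@H](CC(OC)(OC)N(C)C)c1ccccc1
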